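**Plan**

1. Ring labels: A is the phenol ring whose aryloxy carbon is para to its benzylic carbon, B the meta-linked ring on the ring A ether oxygen, C the para-linked ring, D the phenol ring whose hydroxyl is para to its benzylic carbon. Ring A is a catechol monoether, so its C–OH carbon and the neighbouring C–OAr carbon can be read as the carbonyl carbon and the alpha carbon of a cyclohexanone.
2. Retrosynthesis: the ring D hydroxyl is capped as a methyl ether and ring A is taken back to a 2-aryloxycyclohex-2-enone. The bond between the ring B oxygen and the alpha carbon is then cut, which opens the 20-membered ring to a seco 2,3-epoxycyclohexanone bearing the free ring B phenol.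
3. The epoxy ketone comes from a 5-substituted cyclohex-2-enone, cut at C5–C6 and C2=C3 into tert-butyl acetoacetate and a 5-arylpent-2-enal. The enal is cut at its C=C (Wittig) and at the ring D–CH2 bond (Heck with allyl alcohol), the B–C bibenzyl at its central C–C bond (Wittig, diimide) and the C–D diaryl ether at the ring C carbon–oxygen bond (SNAr).
4. Forward order: C–D ether, B–C bibenzyl, three-carbon and then two-carbon extension on ring D, six-membered carbocycle (ring A surrogate), epoxide, 20-membered ring, aromatisation of ring A, demethylation.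
5. Stereochemistry: the target has no stereocentre. The C5 centre of the ring A surrogate (catalyst control) and the two epoxide centres (substrate control) are transient and are erased by the dehydration in step 9 and the aromatisation in step 10.

Key step: step 9

Remark: the numbered starting materials are taken as catalogue compounds. The S amine catalyst in step 7 is used only because it is the common commercial form, so the ring A surrogate is carried as the R-enriched series; the enantiomer or the racemate would serve equally.

**Route**

Step 1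
Reactants: 1 5-bromo-2-methoxyphenol; 2 4-fluorobenzaldehyde
Product: 3 4-(5-bromo-2-methoxyphenoxy)benzaldehyde
Conditions: K2CO3, DMF, 120 °C
Reagents that add atoms: none
Why: Nucleophilic aromatic substitution (SNAr), in which the para formyl group activates the C–F bond toward the phenoxide of 1 while the unactivated C–Br bond is inert.

Step 2
Reactants: 4 3-hydroxybenzyl alcohol
Product: 5 (3-hydroxybenzyl)triphenylphosphonium bromide
Conditions: PPh3·HBr, MeCN, reflux
Reagents that add atoms: triphenylphosphine hydrobromide, [Br-].[PH+](c1ccccc1)(c1ccccc1)c1ccccc1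
Why: Phosphonium salt formation, in which the acid converts the benzylic alcohol into a benzylic electrophile that quaternises triphenylphosphine and the phenol is left untouched.

Step 3
Reactants: 5 (3-hydroxybenzyl)triphenylphosphonium bromide; 3 4-(5-bromo-2-methoxyphenoxy)benzaldehyde
Product: 7 3-[2-[4-(5-bromo-2-methoxyphenoxy)phenyl]ethenyl]phenol as an E/Z mixture, via ylide phenoxide 6 (not isolated)
Conditions: KOtBu (2.2 equiv), THF, 0 °C; then 3, 0 °C to rt
Reagents that add atoms: none
Why: Wittig olefination, in which two equivalents of base give the phenoxide ylide 6 that condenses with aldehyde 3; the alkene geometry is of no concern because the double bond is saturated in step 4.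

Step 4
Reactants: 7 3-[2-[4-(5-bromo-2-methoxyphenoxy)phenyl]ethenyl]phenol
Product: 8 3-[2-[4-(5-bromo-2-methoxyphenoxy)phenyl]ethyl]phenol
Conditions: TsNHNH2 (excess), NaOAc, THF/H2O, reflux
Reagents that add atoms: none
Why: Diimide reduction, in which diimide generated from the sulfonyl hydrazide delivers hydrogen concertedly to the stilbene C=C and, unlike hydrogenation over palladium, leaves the aryl C–Br bond intact.

Step 5
Reactants: 8 3-[2-[4-(5-bromo-2-methoxyphenoxy)phenyl]ethyl]phenol; 9 allyl alcohol (prop-2-en-1-ol)
Product: 10 3-[3-[4-[2-(3-hydroxyphenyl)ethyl]phenoxy]-4-methoxyphenyl]propanal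
Conditions: Pd(OAc)2 (5 mol %), Bu4NCl, NaHCO3, DMF, 90 °C
Reagents that add atoms: none
Why: Heck reaction with an allylic alcohol under phosphine-free ammonium salt conditions, in which the arylpalladium species adds to the terminal alkene carbon and beta-hydride elimination toward the carbinol carbon gives an enol that tautomerises to the 3-arylpropanal.

Step 6
Reactants: 10 3-[3-[4-[2-(3-hydroxyphenyl)ethyl]phenoxy]-4-methoxyphenyl]propanal; 11 (triphenylphosphoranylidene)acetaldehyde
Product: 12 (2E)-5-[3-[4-[2-(3-hydroxyphenyl)ethyl]phenoxy]-4-methoxyphenyl]pent-2-enal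
Conditions: toluene, 80 °C
Reagents that add atoms: none
Why: Wittig olefination with a formyl-stabilised ylide gives the E enal by two-carbon homologation, and the conjugated product is less electrophilic than the saturated aldehyde, which limits a second homologation.

Step 7
Reactants: 12 (2E)-5-[3-[4-[2-(3-hydroxyphenyl)ethyl]phenoxy]-4-methoxyphenyl]pent-2-enal; 13 tert-butyl acetoacetate
Product: 16 (5R)-5-[2-[3-[4-[2-(3-hydroxyphenyl)ethyl]phenoxy]-4-methoxyphenyl]ethyl]cyclohex-2-en-1-one, via Michael adduct 14 (not isolated), via cyclised keto ester 15 (not isolated)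
Conditions: 13 (2 equiv), (S)-2-[diphenyl(trimethylsilyloxy)methyl]pyrrolidine (10 mol %), PhCO2H (10 mol %), toluene, rt; then TsOH·H2O (20 mol %), 80 °C
Reagents that add atoms: none
Why: Amine-catalysed Michael/aldol condensation/decarboxylation annulation of a beta-keto ester with an enal, in which iminium-activated conjugate addition is followed by acid-promoted aldol condensation of the methyl ketone onto the aldehyde and loss of isobutene and CO2, giving the 5-substituted enone without regiochemical ambiguity; the C5 stereocentre is set by the catalyst, whose bulky side arm shields one face of the iminium ion (R expected from the S catalyst), and it is erased again in step 10.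

Step 8
Reactants: 16 (5R)-5-[2-[3-[4-[2-(3-hydroxyphenyl)ethyl]phenoxy]-4-methoxyphenyl]ethyl]cyclohex-2-en-1-one
Product: 17 (1R,4R,6R)-4-[2-[3-[4-[2-(3-hydroxyphenyl)ethyl]phenoxy]-4-methoxyphenyl]ethyl]-7-oxabicyclo[4.1.0]heptan-2-one (trans 2,3-epoxy ketone)
Conditions: 30% aq H2O2, NaOH, MeOH, 0 °C
Reagents that add atoms: hydrogen peroxide, OO
Why: Weitz–Scheffer nucleophilic epoxidation, in which hydroperoxide adds axially to the beta carbon anti to the C5 side chain so that the trans epoxide should predominate (substrate control, and any cis epimer converges in step 9), while at 0 °C the ring B phenoxide is not expected to open the epoxide.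

Step 9
Reactants: 17 (1R,4R,6R)-4-[2-[3-[4-[2-(3-hydroxyphenyl)ethyl]phenoxy]-4-methoxyphenyl]ethyl]-7-oxabicyclo[4.1.0]heptan-2-one
Product: 19 20-membered macrocyclic (5R)-2-aryloxycyclohex-2-en-1-one (ring B oxygen on C2; ethano bridge to ring D on C5; ring D as methyl ether), via hydroxy ketone 18 (not isolated)
Conditions: Cs2CO3 (2 equiv), MeCN, 70 °C, 17 added by syringe pump to about 1 mM final concentration
Reagents that add atoms: none
Why: The caesium phenoxide of ring B attacks C2, the epoxide carbon alpha to the carbonyl, in an SN2 step with inversion to give the trans 2-aryloxy-3-hydroxy ketone 18, whose acidic alpha hydrogen is then removed and hydroxide expelled (E1cB) to give the conjugated 2-aryloxy enone 19. The closest known reaction type is the base-mediated intermolecular opening of 2,3-epoxycyclohexanones by phenoxides to 2-aryloxycyclohex-2-enones, here run intramolecularly under high dilution. The 20-membered ring closes by O-alkylation at an sp3 carbon of a flexible ring (macro-etherification, exo with respect to the breaking epoxide C–O bond), so no metal-mediated coupling onto a flat, unactivated arene is required. The only new stereocentre, C2 of 18, arises by inversion and disappears on dehydration, so 19 gains none and both epoxide epimers of 17 converge. Alpha over beta regioselectivity is secured by the carbonyl group, which accelerates substitution at the adjacent carbon as in an alpha-halo ketone, and by the irreversible dehydration open only to the alpha adduct; ring closure over oligomerisation is secured by slow addition, and the methyl ether on ring D leaves a single phenoxide nucleophile.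

Step 10
Reactants: 19 20-membered macrocyclic (5R)-2-aryloxycyclohex-2-en-1-one
Product: 21 ring D methyl ether of the target (ring A as free phenol), via dienone 20 (not isolated)
Conditions: Pd(O2CCF3)2 (5 mol %), 2-(dimethylamino)pyridine (10 mol %), TsOH·H2O (20 mol %), O2 (1 atm), DMSO, 80 °C
Reagents that add atoms: none
Why: Palladium-catalysed aerobic dehydrogenation of a cyclohexenone, in which palladation at C6 and beta-hydride elimination from C5 give the cross-conjugated dienone 20 that tautomerises to the phenol and so removes the last stereocentre.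

Step 11
Reactants: 21 ring D methyl ether of the target
Product: 22 CNP0329842.0 (target)
Conditions: BBr3, CH2Cl2, −78 °C to 0 °C; then H2O
Reagents that add atoms: none
Why: Lewis acid ether cleavage (BBr3 demethylation), in which bromide attacks the methyl group of the boron-complexed aryl methyl ether while the two diaryl ether bonds are not cleaved.

**Compound list**

1 | 5-bromo-2-methoxyphenol | COc1ccc(Br)cc1O | starting material
2 | 4-fluorobenzaldehyde | O=Cc1ccc(F)cc1 | starting material
3 | 4-(5-bromo-2-methoxyphenoxy)benzaldehyde | COc1ccc(Br)cc1Oc1ccc(C=O)cc1 | intermediate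
4 | 3-hydroxybenzyl alcohol | OCc1cccc(O)c1 | starting material
5 | (3-hydroxybenzyl)triphenylphosphonium bromide | [Br-].Oc1cccc(C[P+](c2ccccc2)(c2ccccc2)c2ccccc2)c1 | intermediate
6 | potassium 3-[(triphenylphosphoranylidene)methyl]phenoxide (ylide phenoxide, not isolated) | [K+].[O-]c1cccc(C=P(c2ccccc2)(c2ccccc2)c2ccccc2)c1 | intermediate
7 | 3-[2-[4-(5-bromo-2-methoxyphenoxy)phenyl]ethenyl]phenol (E/Z mixture, geometry left open) | COc1ccc(Br)cc1Oc1ccc(C=Cc2cccc(O)c2)cc1 | intermediate
8 | 3-[2-[4-(5-bromo-2-methoxyphenoxy)phenyl]ethyl]phenol | COc1ccc(Br)cc1Oc1ccc(CCc2cccc(O)c2)cc1 | intermediate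
9 | allyl alcohol (prop-2-en-1-ol) | C=CCO | starting material
10 | 3-[3-[4-[2-(3-hydroxyphenyl)ethyl]phenoxy]-4-methoxyphenyl]propanal | COc1ccc(CCC=O)cc1Oc1ccc(CCc2cccc(O)c2)cc1 | intermediate
11 | (triphenylphosphoranylidene)acetaldehyde | O=CC=P(c1ccccc1)(c1ccccc1)c1ccccc1 | starting material
12 | (2E)-5-[3-[4-[2-(3-hydroxyphenyl)ethyl]phenoxy]-4-methoxyphenyl]pent-2-enal | COc1ccc(CC/C=C/C=O)cc1Oc1ccc(CCc2cccc(O)c2)cc1 | intermediate
13 | tert-butyl acetoacetate | CC(=O)CC(=O)OC(C)(C)C | starting material
14 | tert-butyl (3R)-2-acetyl-3-[2-[3-[4-[2-(3-hydroxyphenyl)ethyl]phenoxy]-4-methoxyphenyl]ethyl]-5-oxopentanoate (Michael adduct, C2 epimers, not isolated) | CC(=O)C(C(=O)OC(C)(C)C)[C@@H](CC=O)CCc1ccc(OC)c(Oc2ccc(CCc3cccc(O)c3)cc2)c1 | intermediate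
15 | tert-butyl (6R)-6-[2-[3-[4-[2-(3-hydroxyphenyl)ethyl]phenoxy]-4-methoxyphenyl]ethyl]-2-oxocyclohex-3-ene-1-carboxylate (C1 epimers, not isolated) | CC(C)(C)OC(=O)C1C(=O)C=CC[C@H]1CCc1ccc(OC)c(Oc2ccc(CCc3cccc(O)c3)cc2)c1 | intermediate
16 | (5R)-5-[2-[3-[4-[2-(3-hydroxyphenyl)ethyl]phenoxy]-4-methoxyphenyl]ethyl]cyclohex-2-en-1-one | COc1ccc(CC[C@@H]2CC=CC(=O)C2)cc1Oc1ccc(CCc2cccc(O)c2)cc1 | intermediate
17 | (1R,4R,6R)-4-[2-[3-[4-[2-(3-hydroxyphenyl)ethyl]phenoxy]-4-methoxyphenyl]ethyl]-7-oxabicyclo[4.1.0]heptan-2-one (epoxide oxygen trans to the side chain) | COc1ccc(CC[C@@H]2C[C@H]3O[C@H]3C(=O)C2)cc1Oc1ccc(CCc2cccc(O)c2)cc1 | intermediate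
18 | macrocyclic (2S,3R,5R)-2-aryloxy-3-hydroxycyclohexan-1-one: ring B oxygen on C2, hydroxyl on C3, ethano bridge to ring D on C5 (not isolated) | O=C1C[C@H]2C[C@@H](O)[C@@H]1Oc1cccc(c1)CCc1ccc(cc1)Oc1cc(ccc1OC)CC2 | intermediate
19 | 20-membered macrocyclic (5R)-2-aryloxycyclohex-2-en-1-one: ring B oxygen on C2, ethano bridge to ring D on C5, ring D as methyl ether | O=C1C[C@H]2CC=C1Oc1cccc(c1)CCc1ccc(cc1)Oc1cc(ccc1OC)CC2 | intermediate
20 | macrocyclic 2-aryloxy-5-alkylcyclohexa-2,5-dien-1-one, keto tautomer of 21 (not isolated) | O=C1C=C2CC=C1Oc1cccc(c1)CCc1ccc(cc1)Oc1cc(ccc1OC)CC2 | intermediate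
21 | ring D methyl ether of the target, ring A as free phenol | Oc1cc2ccc1Oc1cccc(c1)CCc1ccc(cc1)Oc1cc(ccc1OC)CC2 | intermediate
22 | CNP0329842.0 | Oc1cc2ccc1Oc1cccc(c1)CCc1ccc(cc1)Oc1cc(ccc1O)CC2 | target

**Count and risks**

Total step count: 11. Longest linear sequence: 10 steps (steps 1 and 3 to 11, from 1 and 2); step 2 is a one-step side branch.

Steps most likely to fail:

Step 9. The phenoxide may react with the epoxy ketone of a second molecule (oligomerisation), or the base may isomerise the epoxy ketone to the diosphenol before the ring closes. The fallback makes the same oxygen–carbon bond by displacement at an alpha-bromo ketone. It sets out from 16: conjugate reduction with LiBH(sec-Bu)3 (2.2 equiv, THF, −78 °C) and trapping of the regiodefined enolate and the phenoxide with Me3SiCl should give the bis-silylated enol ether F1. NBS at −78 °C followed by aqueous work-up should give the 2-bromo ketone F2 with the ring B phenol free again. Macro-Williamson etherification (K2CO3, MeCN, high dilution) should close the 20-membered ring to the saturated 2-aryloxy ketone F3. Two-fold aerobic dehydrogenation of F3 under the conditions of step 10 then returns to the route at 21.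

Step 7. The keto ester may add to the aldehyde carbon instead of the beta carbon, the acid stage may stop short of full condensation and decarboxylation, or isobutene may alkylate an electron-rich ring. The fallback builds the ring through a symmetric dione and sets out from 10. Wittig reaction with 1-(triphenylphosphoranylidene)propan-2-one should give the enone F4. Michael addition and Claisen cyclisation with dimethyl malonate (NaOMe, MeOH, reflux), then saponification and acidic decarboxylation, should give the dione F5. MeOH with TsOH should give the racemic vinylogous ester F6. Reduction with LiAlH4 followed by aqueous HCl (carbonyl transposition) returns to the route at 16, here as the racemate, which serves equally.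

Step 10. Palladation at the alpha' position may be slow in the macrocycle, and prolonged heating under oxygen may degrade the electron-rich phenol that forms. The fallback fixes the site of dehydrogenation in a separate kinetic enolisation and sets out from 19. LiN(iPr)2 in THF at −78 °C and Me3SiCl should give the cross-conjugated silyl dienol ether F7. Saegusa–Ito oxidation with one equivalent of Pd(OAc)2 in MeCN at rt should give dienone 20, whose tautomerisation returns to the route at 21.

**Further compounds**

F1 | step 9 | trimethylsilyl enol ether of the 2,3-dihydro ketone of 16 (double bond between C1 and C2) with the ring B phenol as trimethylsilyl ether; side-chain centre as in 16 | COc1ccc(CC[C@@H]2CCC=C(O[Si](C)(C)C)C2)cc1Oc1ccc(CCc2cccc(O[Si](C)(C)C)c2)cc1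
F2 | step 9 | 2-bromo-5-[2-[3-[4-[2-(3-hydroxyphenyl)ethyl]phenoxy]-4-methoxyphenyl]ethyl]cyclohexan-1-one (C2 epimers; C5 as in 16) | COc1ccc(CC[C@@H]2CCC(Br)C(=O)C2)cc1Oc1ccc(CCc2cccc(O)c2)cc1
F3 | step 9 | macrocyclic 2-aryloxycyclohexan-1-one, the 2,3-dihydro derivative of 19 (C2 epimers) | O=C1C[C@H]2CCC1Oc1cccc(c1)CCc1ccc(cc1)Oc1cc(ccc1OC)CC2
F4 | step 7 | (3E)-6-[3-[4-[2-(3-hydroxyphenyl)ethyl]phenoxy]-4-methoxyphenyl]hex-3-en-2-one | COc1ccc(CC/C=C/C(C)=O)cc1Oc1ccc(CCc2cccc(O)c2)cc1
F5 | step 7 | 5-[2-[3-[4-[2-(3-hydroxyphenyl)ethyl]phenoxy]-4-methoxyphenyl]ethyl]cyclohexane-1,3-dione | COc1ccc(CCC2CC(=O)CC(=O)C2)cc1Oc1ccc(CCc2cccc(O)c2)cc1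
F6 | step 7 | racemic 3-methoxy-5-[2-[3-[4-[2-(3-hydroxyphenyl)ethyl]phenoxy]-4-methoxyphenyl]ethyl]cyclohex-2-en-1-one | COC1=CC(=O)CC(CCc2ccc(OC)c(Oc3ccc(CCc4cccc(O)c4)cc3)c2)C1
F7 | step 10 | macrocyclic silyl dienol ether of 19: trimethylsilyloxy on C1, double bonds C1=C6 and C2=C3, side-chain centre as in 19 | C[Si](C)(C)OC1=C[C@H]2CC=C1Oc1cccc(c1)CCc1ccc(cc1)Oc1cc(ccc1OC)CC2
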